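(The earlier runs and the new flask come from a simulation for substances that don't exist; noise was put on by code.)

Reckon this flask by its free catalyst, the smallest charge at 0.36 mM, against 0.56 mM of added ligand, 0.13 M of left-handed substrate and 0.260 M of reagent.

| flask | left-handed substrate | right-handed substrate | reagent | free catalyst | added ligand | remark | time |
|---|---|---|---|---|---|---|---|
| east | 0.087 M | 0.087 M | 0.26 M | 0.36 mM | 0.56 mM | run made earlier |  |
| north | 0.20 M | 0.20 M | 0.26 M | 0.36 mM | 0.56 mM | run made earlier |  |
| north-west | 0.13 M | 0.13 M | 0.26 M | 0.36 mM | 1.1 mM | run made earlier |  |
| flask | 0.13 M | 0.13 M | 0.260 M | 0.36 mM | 0.56 mM |  | 30 min |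

- east (time / min: left-handed product / %, right-handed product / %): 5.00: 2.8, 0; 10.0: 4.1, 0.6; 15.0: 5.7, 0.9; 20.0: 6.5, 1.4; 25.0: 7.4, 1.5
- north (time / min: left-handed product / %, right-handed product / %): 2.00: 1.1, 0.4; 6.00: 3.4, 0.6; 12.0: 4.6, 1.3; 15.0: 5.7, 0.7; 25.0: 7.8, 1.4
- north-west (time / min: left-handed product / %, right-handed product / %): 2.00: 0.4, 0.3; 6.00: 1.5, 0.4; 12.0: 2.9, 0; 15.0: 3.4, 0.6; 25.0: 4.7, 0.7

(each reading ± 0.3 percentage points)

- free catalyst is single-handed; left-handed substrate and right-handed substrate are mirror images of each other, charged as a racemate, each of them at the stated concentration
- the analysis behind the earlier runs scatters by 0.3 percentage points, standard deviation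
- an excess is below zero if the other one leads

- excess of left-handed product over right-handed product in the product at 40 s
- excess of left-handed product over right-handed product in the product at 30 min
- part of the left-handed substrate and right-handed substrate charged together that has reacted at 30 min

The flask shares its reagent, free catalyst and added ligand charges with east and north, whose substrate charges stand 2.30 times apart. Yet at 25.0 min east has reacted 8.90% of the charge and north 9.20%, so pool the two runs as X, the part of both substrates reacted, and apply it to the flask.

Early rate, up to 15.0 min: X = 6.50%, so 0.00433 /min

Late rate, up to 25.0 min: X = 9.05%, so 0.00255 /min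

Straight on to 30 min: X = 10.3%

The straight line is the weak link. The late rate is 0.588 of the early one, while at that X substrate and reagent in this flask, whose reagent charge equals its two substrate charges together, each stand near 90.9% of their charge, a drop larger than their use explains, so I put the loss on the catalyst and let the rate keep falling. The window middles lie 12.5 min apart, and the last window's middle lies 7.50 min further on.

End rate: 0.00186 /min

X at 30 min: 9.98%

Substrate reacted per catalyst charged, the turnover number: n = X · (both substrate charges) / (catalyst charge) = 72.1

The forecast gives 71% at 40 s, 68% at 30 min and 10% reacted, holding that “the reaction is first order in substrate”.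

The flask gives 66.6%, 66.6% and 9.58%, which is 69.2 turnovers against the reckoned 72.1.

    reagent + free catalyst + left-handed substrate → free catalyst + left-handed product (k = 430 /M²/min)
    reagent + free catalyst + right-handed substrate → free catalyst + right-handed product (k = 86.0 /M²/min)
    left-handed substrate ⇌ right-handed substrate (k = 1.80 /min)
    2 free catalyst → spent catalyst A (k = 40.0 /M/min)
    free catalyst → spent catalyst B (k = 0.150 /min)
    free catalyst + added ligand ⇌ idle complex (K = 7400 /M, k = 4100 /M/min)

In this flask at 30.0 min, spent catalyst B holds 65.8% of the catalyst charged. Now take a neighbour flask with 6.1 × 10⁻⁴ M of free catalyst and the other charges held: 69.2 turnovers on that charge come to 16.2% reacted, and that flask gives 15.8%.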